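**Retrosynthetic overview**
- Target ⇐ O-demethylation of the 5,7-dimethoxyflavone ⇐ acid cyclodehydration of an o-hydroxyaryl 1,3-diketone (pyranone ring C closed last).
- Diketone ⇐ crossed Claisen condensation of a chiral piperidinyl o-hydroxyacetophenone enolate with methyl benzoate (the key fragment union; forms the flavone C2–C3 bond and brings in ring B).
- Acetophenone ⇐ ortho-acylation of 3,5-dimethoxy-4-(piperidin-2-yl)phenol; the single free OH para to the piperidine-bearing carbon fixes 6- over 8-substitution.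
- Piperidine ⇐ ring-closing metathesis and hydrogenation of an N-allyl homoallylamine ⇐ diastereoselective allylation of the (S)-tert-butanesulfinyl imine of 4-benzyloxy-2,6-dimethoxybenzaldehyde (sets R).
- Ring order: ring A is bought, the piperidine is built second, ring C is closed last.

Assumption: 4-hydroxy-2,6-dimethoxybenzaldehyde (compound 1, the backbone-amide-linker aldehyde) is taken as a commercial starting material; the stereocentre in the given SMILES is read as (R) at piperidine C-2.

**Route**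

Step 1
Reactants: 1 4-hydroxy-2,6-dimethoxybenzaldehyde; 2 benzyl bromide
Product: 3 4-(benzyloxy)-2,6-dimethoxybenzaldehyde
Conditions: BnBr, K2CO3, DMF, rt
Reagents that add atoms: benzyl bromide (2), BrCc1ccccc1
Why: Williamson ether synthesis on the acidic para-formyl phenol marks the one oxygen that must later be free to direct the acylation and close the pyranone.

Step 2
Reactants: 3 4-(benzyloxy)-2,6-dimethoxybenzaldehyde; 4 (S)-2-methylpropane-2-sulfinamide
Product: 5 (S,E)-N-[4-(benzyloxy)-2,6-dimethoxybenzylidene]-2-methylpropane-2-sulfinamide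
Conditions: Ti(OEt)4 (2 equiv), THF, 65 °C
Reagents that add atoms: (S)-2-methylpropane-2-sulfinamide (4), CC(C)(C)[S@](=O)N
Why: Ellman imine condensation, in which Ti(OEt)4 acts as Lewis acid and water scavenger, drives even this electron-rich, di-ortho-substituted aldehyde to the E N-sulfinyl aldimine.

Step 3
Reactants: 5 (S,E)-N-[4-(benzyloxy)-2,6-dimethoxybenzylidene]-2-methylpropane-2-sulfinamide; 6 allyl bromide
Product: 7 (S)-N-[(1R)-1-[4-(benzyloxy)-2,6-dimethoxyphenyl]but-3-en-1-yl]-2-methylpropane-2-sulfinamide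
Conditions: indium powder, allyl bromide, THF, 60 °C; then H2O; chromatography to a single diastereomer
Reagents that add atoms: allyl bromide (6), C=CCBr
Why: Indium-mediated Barbier allylation of the C=N bond (the aza counterpart of a carbonyl allylation) runs through a six-membered chair transition state with indium held by the sulfinyl oxygen, so the (S)-sulfinyl group delivers the allyl group to the Re face of the E-aldimine and sets the (R) carbon stereocentre.

Step 4
Reactants: 7 (S)-N-[(1R)-1-[4-(benzyloxy)-2,6-dimethoxyphenyl]but-3-en-1-yl]-2-methylpropane-2-sulfinamide; 6 allyl bromide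
Product: 8 (S)-N-allyl-N-[(1R)-1-[4-(benzyloxy)-2,6-dimethoxyphenyl]but-3-en-1-yl]-2-methylpropane-2-sulfinamide
Conditions: LiN(SiMe3)2, allyl bromide, DMF, −20 °C to rt
Reagents that add atoms: allyl bromide (6), C=CCBr
Why: SN2 N-alkylation of the lithiated sulfinamide with the reactive allylic bromide installs the second alkene without touching the carbon or sulfur stereocentres.

Step 5
Reactants: 8 (S)-N-allyl-N-[(1R)-1-[4-(benzyloxy)-2,6-dimethoxyphenyl]but-3-en-1-yl]-2-methylpropane-2-sulfinamide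
Product: 9 (2R)-2-[4-(benzyloxy)-2,6-dimethoxyphenyl]-1-[(S)-tert-butylsulfinyl]-1,2,3,6-tetrahydropyridine
Conditions: second-generation Grubbs catalyst (H2IMes)(PCy3)Cl2Ru=CHPh (5 mol %), CH2Cl2, 40 °C
Reagents that add atoms: none
Why: Ring-closing metathesis of two terminal alkenes to an unstrained six-membered ring is driven by loss of ethene and does not involve the stereocentre.

Step 6
Reactants: 9 (2R)-2-[4-(benzyloxy)-2,6-dimethoxyphenyl]-1-[(S)-tert-butylsulfinyl]-1,2,3,6-tetrahydropyridine
Product: 10 (2R)-2-[4-(benzyloxy)-2,6-dimethoxyphenyl]-1,2,3,6-tetrahydropyridine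
Conditions: HCl (4 M in dioxane), MeOH, 0 °C; aq. NaHCO3 work-up
Reagents that add atoms: none
Why: Acid-catalysed methanolysis of the S–N bond removes the auxiliary quickly at 0 °C, which keeps the electron-rich benzylic C–N bond from ionising.

Step 7
Reactants: 10 (2R)-2-[4-(benzyloxy)-2,6-dimethoxyphenyl]-1,2,3,6-tetrahydropyridine; 11 formaldehyde
Product: 12 (2R)-2-[4-(benzyloxy)-2,6-dimethoxyphenyl]-1-methyl-1,2,3,6-tetrahydropyridine
Conditions: 37% aq. HCHO, NaBH(OAc)3, ClCH2CH2Cl, rt
Reagents that add atoms: formaldehyde (11), C=O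
Why: Reductive amination with NaBH(OAc)3 methylates the secondary amine once and cleanly, and is done while the phenol is still benzylated so the arene cannot undergo a phenolic Mannich reaction with formaldehyde.

Step 8
Reactants: 12 (2R)-2-[4-(benzyloxy)-2,6-dimethoxyphenyl]-1-methyl-1,2,3,6-tetrahydropyridine
Product: 13 3,5-dimethoxy-4-[(2R)-1-methylpiperidin-2-yl]phenol
Conditions: H2 (1 atm), 10% Pd/C, MeOH, rt
Reagents that add atoms: none
Why: Catalytic hydrogenation saturates the ring alkene and hydrogenolysis cleaves the aryl benzyl ether, both much faster under neutral conditions than cleavage of the hindered cyclic benzylic C–N bond.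

Step 9
Reactants: 13 3,5-dimethoxy-4-[(2R)-1-methylpiperidin-2-yl]phenol; 14 acetic anhydride
Product: 16 1-{6-hydroxy-2,4-dimethoxy-3-[(2R)-1-methylpiperidin-2-yl]phenyl}ethan-1-one, via aryl acetate 15 (not isolated)
Conditions: Ac2O, BF3·OEt2, CH2Cl2, 0 °C to rt; then aq. NaOH work-up
Reagents that add atoms: acetic anhydride (14), CC(=O)OC(C)=O
Why: O-acetylation followed by BF3-promoted Fries rearrangement (ortho Friedel–Crafts acylation) can give only one ketone, because the para position is blocked and the two ortho positions are equivalent.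

Step 10
Reactants: 16 1-{6-hydroxy-2,4-dimethoxy-3-[(2R)-1-methylpiperidin-2-yl]phenyl}ethan-1-one; 17 methyl benzoate
Product: 18 1-{6-hydroxy-2,4-dimethoxy-3-[(2R)-1-methylpiperidin-2-yl]phenyl}-3-phenylpropane-1,3-dione
Conditions: NaH (5 equiv), methyl benzoate (3 equiv), DMF, 0 °C to rt; AcOH quench
Reagents that add atoms: methyl benzoate (17), COC(=O)c1ccccc1
Why: Crossed Claisen condensation of the phenoxide-enolate dianion with the non-enolisable ester joins the two fragments and is pulled to completion by deprotonation of the 1,3-diketone product.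

Step 11
Reactants: 18 1-{6-hydroxy-2,4-dimethoxy-3-[(2R)-1-methylpiperidin-2-yl]phenyl}-3-phenylpropane-1,3-dione
Product: 19 5,7-dimethoxy-6-[(2R)-1-methylpiperidin-2-yl]-2-phenyl-4H-chromen-4-one
Conditions: conc. HCl, AcOH, 50 °C
Reagents that add atoms: none
Why: Acid-catalysed cyclodehydration of the o-hydroxyaryl 1,3-diketone closes the pyranone through the only free phenol, the one para to the piperidinyl carbon, so the 6-substituted flavone is the only possible regioisomer.

Step 12
Reactants: 19 5,7-dimethoxy-6-[(2R)-1-methylpiperidin-2-yl]-2-phenyl-4H-chromen-4-one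
Product: 20 5,7-dihydroxy-6-[(2R)-1-methylpiperidin-2-yl]-2-phenyl-4H-chromen-4-one
Conditions: BBr3 (6 equiv), CH2Cl2, −78 °C to rt; then H2O, pH 8
Reagents that add atoms: none
Why: BBr3 Lewis-acid cleavage of aryl methyl ethers removes both methoxy groups (the 5-oxygen is chelation-activated by the carbonyl) at or below room temperature, mild enough to leave the benzylic amine stereocentre and the 6-substitution pattern intact.

**Compound list**

1 | 4-hydroxy-2,6-dimethoxybenzaldehyde | COc1cc(O)cc(OC)c1C=O | starting material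
2 | benzyl bromide | BrCc1ccccc1 | starting material
3 | 4-(benzyloxy)-2,6-dimethoxybenzaldehyde | COc1cc(OCc2ccccc2)cc(OC)c1C=O | intermediate
4 | (S)-2-methylpropane-2-sulfinamide | CC(C)(C)[S@](=O)N | starting material
5 | (S,E)-N-[4-(benzyloxy)-2,6-dimethoxybenzylidene]-2-methylpropane-2-sulfinamide | CC(C)(C)[S@](=O)/N=C/c1c(OC)cc(OCc2ccccc2)cc1OC | intermediate
6 | allyl bromide | C=CCBr | starting material
7 | (S)-N-[(1R)-1-[4-(benzyloxy)-2,6-dimethoxyphenyl]but-3-en-1-yl]-2-methylpropane-2-sulfinamide | C=CC[C@@H](N[S@@](=O)C(C)(C)C)c1c(OC)cc(OCc2ccccc2)cc1OC | intermediate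
8 | (S)-N-allyl-N-[(1R)-1-[4-(benzyloxy)-2,6-dimethoxyphenyl]but-3-en-1-yl]-2-methylpropane-2-sulfinamide | C=CC[C@@H](N(CC=C)[S@@](=O)C(C)(C)C)c1c(OC)cc(OCc2ccccc2)cc1OC | intermediate
9 | (2R)-2-[4-(benzyloxy)-2,6-dimethoxyphenyl]-1-[(S)-tert-butylsulfinyl]-1,2,3,6-tetrahydropyridine | CC(C)(C)[S@](=O)N1CC=CC[C@@H]1c1c(OC)cc(OCc2ccccc2)cc1OC | intermediate
10 | (2R)-2-[4-(benzyloxy)-2,6-dimethoxyphenyl]-1,2,3,6-tetrahydropyridine | N1CC=CC[C@@H]1c1c(OC)cc(OCc2ccccc2)cc1OC | intermediate
11 | formaldehyde | C=O | starting material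
12 | (2R)-2-[4-(benzyloxy)-2,6-dimethoxyphenyl]-1-methyl-1,2,3,6-tetrahydropyridine | CN1CC=CC[C@@H]1c1c(OC)cc(OCc2ccccc2)cc1OC | intermediate
13 | 3,5-dimethoxy-4-[(2R)-1-methylpiperidin-2-yl]phenol | CN1CCCC[C@@H]1c1c(OC)cc(O)cc1OC | intermediate
14 | acetic anhydride | CC(=O)OC(C)=O | starting material
15 | 3,5-dimethoxy-4-[(2R)-1-methylpiperidin-2-yl]phenyl acetate | CN1CCCC[C@@H]1c1c(OC)cc(OC(C)=O)cc1OC | intermediate
16 | 1-{6-hydroxy-2,4-dimethoxy-3-[(2R)-1-methylpiperidin-2-yl]phenyl}ethan-1-one | CN1CCCC[C@@H]1c1c(OC)cc(O)c(C(C)=O)c1OC | intermediate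
17 | methyl benzoate | COC(=O)c1ccccc1 | starting material
18 | 1-{6-hydroxy-2,4-dimethoxy-3-[(2R)-1-methylpiperidin-2-yl]phenyl}-3-phenylpropane-1,3-dione | CN1CCCC[C@@H]1c1c(OC)cc(O)c(C(=O)CC(=O)c2ccccc2)c1OC | intermediate
19 | 5,7-dimethoxy-6-[(2R)-1-methylpiperidin-2-yl]-2-phenyl-4H-chromen-4-one | CN1CCCC[C@@H]1c1c(OC)cc2oc(-c3ccccc3)cc(=O)c2c1OC | intermediate
20 | 5,7-dihydroxy-6-[(2R)-1-methylpiperidin-2-yl]-2-phenyl-4H-chromen-4-one | CN1CCCC[C@@H]1c1c(O)cc2oc(-c3ccccc3)cc(=O)c2c1O | target

**Totals**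

Total step count: 12. Longest linear sequence: 12 steps (fully linear from compound 1).

**Steps most likely to fail**

Step 3 (allylation of the sulfinyl imine). The aldimine is electron-rich and flanked by two ortho-methoxy groups, so addition may be slow and the ortho oxygens may compete for the metal and erode the facial bias. The fallback sets out from 5 and comes back at 7. The titanium enolate of methyl acetate (LiN(iPr)2, then ClTi(OiPr)3, THF, −78 °C) adds to 5 in an Ellman-type Mannich reaction through a closed six-membered transition state to give methyl (3R)-3-[4-(benzyloxy)-2,6-dimethoxyphenyl]-3-{[(S)-tert-butylsulfinyl]amino}propanoate F1. Reduction with iBu2AlH (CH2Cl2, −78 °C) gives the aldehyde (S)-N-[(1R)-1-[4-(benzyloxy)-2,6-dimethoxyphenyl]-3-oxopropyl]-2-methylpropane-2-sulfinamide F2, and Wittig methylenation (Ph3P=CH2, THF, −78 to 0 °C) delivers 7.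

Step 4 (N-allylation of the sulfinamide). The nitrogen sits between the tert-butylsulfinyl group and a di-ortho-substituted benzylic carbon, so intermolecular alkylation may stall. The fallback sets out from 7 and comes back at 13, replacing N-alkylation by N-acylation. HCl in MeOH at 0 °C frees the amine (1R)-1-[4-(benzyloxy)-2,6-dimethoxyphenyl]but-3-en-1-amine F3, and acryloyl chloride with Et3N gives N-[(1R)-1-[4-(benzyloxy)-2,6-dimethoxyphenyl]but-3-en-1-yl]prop-2-enamide F4. Ring-closing metathesis (second-generation Grubbs catalyst, CH2Cl2, 40 °C) gives the lactam (6R)-6-[4-(benzyloxy)-2,6-dimethoxyphenyl]-5,6-dihydropyridin-2(1H)-one F5, and NaH with MeI gives (6R)-6-[4-(benzyloxy)-2,6-dimethoxyphenyl]-1-methyl-5,6-dihydropyridin-2(1H)-one F6. Hydrogenation over Pd/C saturates the alkene and removes the benzyl group to give (6R)-6-(4-hydroxy-2,6-dimethoxyphenyl)-1-methylpiperidin-2-one F7, which LiAlH4 (THF, reflux) reduces to 13.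

Step 9 (Lewis-acid acylation). The substrate carries a basic amine that ties up the Lewis acid and an electron-rich benzylic C–N bond that could ionise and racemise, and an ortho-methoxy group could be cleaved if the reaction is forced. The fallback sets out from 13 and comes back at 16 by an anionic route that uses no Lewis acid. NaH and MOMCl (THF, 0 °C) give (2R)-2-[2,6-dimethoxy-4-(methoxymethoxy)phenyl]-1-methylpiperidine F8. Directed ortho-lithiation with n-BuLi (THF, 0 °C) at one of the two equivalent positions between the OMOM and OMe groups, then N-methoxy-N-methylacetamide, gives 1-{2,4-dimethoxy-6-(methoxymethoxy)-3-[(2R)-1-methylpiperidin-2-yl]phenyl}ethan-1-one F9. Brief HCl in MeOH at rt removes the MOM group to give 16.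

**Further compounds**

F1 | step 3 | methyl (3R)-3-[4-(benzyloxy)-2,6-dimethoxyphenyl]-3-{[(S)-tert-butylsulfinyl]amino}propanoate | COC(=O)C[C@@H](N[S@@](=O)C(C)(C)C)c1c(OC)cc(OCc2ccccc2)cc1OC
F2 | step 3 | (S)-N-[(1R)-1-[4-(benzyloxy)-2,6-dimethoxyphenyl]-3-oxopropyl]-2-methylpropane-2-sulfinamide | O=CC[C@@H](N[S@@](=O)C(C)(C)C)c1c(OC)cc(OCc2ccccc2)cc1OC
F3 | step 4 | (1R)-1-[4-(benzyloxy)-2,6-dimethoxyphenyl]but-3-en-1-amine | C=CC[C@@H](N)c1c(OC)cc(OCc2ccccc2)cc1OC
F4 | step 4 | N-[(1R)-1-[4-(benzyloxy)-2,6-dimethoxyphenyl]but-3-en-1-yl]prop-2-enamide | C=CC[C@@H](NC(=O)C=C)c1c(OC)cc(OCc2ccccc2)cc1OC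
F5 | step 4 | (6R)-6-[4-(benzyloxy)-2,6-dimethoxyphenyl]-5,6-dihydropyridin-2(1H)-one | O=C1C=CC[C@@H](N1)c1c(OC)cc(OCc2ccccc2)cc1OC
F6 | step 4 | (6R)-6-[4-(benzyloxy)-2,6-dimethoxyphenyl]-1-methyl-5,6-dihydropyridin-2(1H)-one | CN1C(=O)C=CC[C@@H]1c1c(OC)cc(OCc2ccccc2)cc1OC
F7 | step 4 | (6R)-6-(4-hydroxy-2,6-dimethoxyphenyl)-1-methylpiperidin-2-one | CN1C(=O)CCC[C@@H]1c1c(OC)cc(O)cc1OC
F8 | step 9 | (2R)-2-[2,6-dimethoxy-4-(methoxymethoxy)phenyl]-1-methylpiperidine | CN1CCCC[C@@H]1c1c(OC)cc(OCOC)cc1OC
F9 | step 9 | 1-{2,4-dimethoxy-6-(methoxymethoxy)-3-[(2R)-1-methylpiperidin-2-yl]phenyl}ethan-1-one | CN1CCCC[C@@H]1c1c(OC)cc(OCOC)c(C(C)=O)c1OC
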